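The data come from a simulation for substances that don't exist, noise included.

| flask | free monomer | transfer agent | initiator | remark | time |
|---|---|---|---|---|---|
| amber | 0.20 M | 0.020 M | 0.51 mol% | run made earlier |  |
| zeta | 0.20 M | 0.0200 M | 0.34 mol% |  | 6.0 min |
| delta | 0.30 M | 0.0200 M | 0.34 mol% |  | 6.0 min |

amber run (percent of the free monomer charged)

| time / s | monomer in chains / % | free monomer / % |
|---|---|---|
| 10.0 | 0.2 | 96.1 |
| 15.0 | 0.9 | 94.2 |
| 25.0 | 1.1 | 90.5 |
| 40.0 | 2.2 | 85.2 |
| 80.0 | 3.6 | 71.9 |

(scatter of a reading: 0.3 percentage points)

1. which of the two ends with the longer chains by the average number of monomer units in a chain (chains begun, living or dead) ("neither" if they lie within 10%) (zeta / delta / neither)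
2. average number of monomer units in a chain (chains begun, living or dead) at the end, zeta
3. average number of monomer units in a chain (chains begun, living or dead) at the end, delta

- the average divides the monomer in chains by the number of chains begun, living and dead together
- the numbers in the tables scatter by 0.3 percentage points (one standard deviation)
- the earlier runs do not show the number of chains; that part of a forecast is a guess
- no earlier run changes the charge of initiator; that part of a forecast is a guess

Amber is your one earlier run, so ask it first how fast free monomer leaves. The fraction left falls along a single exponential, so the fractional rate is nearly constant, and you can freeze it. Take the last reading and call the result the loss constant 0.247 min⁻¹, a pseudo-first-order constant: the share of what is present that goes each minute. As a check, it gives 84.8% left at 40.0 s, and amber reads 85.2%.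

This constant is a reading from amber, and no earlier run changes the initiator, so carrying it to zeta and delta is my own assumption. On that assumption, zeta and delta each start with the fractional rate 0.247 min⁻¹. The fractional rate then holds, while the rate in charge per minute falls along with the free monomer, and by 6.0 min my reckoning has it down by a factor of 4.40. So I reckon 22.7% of the charge left in each of the two flasks.

Lost monomer is not the same as chains, though: amber's last reading has 3.6% in chains against 28.1% lost. Length divides the monomer in chains by the chains begun, and amber doesn't show that number, so I commit to no length.

The forecast differs from my reckoning in giving lengths: it says delta, with 6 units in zeta (range 1 to 20) and 9 in delta (range 1.4 to 28), on the ground that “Delta has the higher monomer-to-agent ratio”.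

Zeta ends at 114 units and delta at 170, so delta has the longer chains, and both lengths stand near 19.0 times the forecast's figures.

    free monomer + initiator → living end + monomer in chains (k = 6.40 M⁻¹ min⁻¹)
    free monomer + living end → monomer in chains + living end, rate k2*[living end]*[free monomer] (k = 310 M⁻¹ min⁻¹)
    living end + transfer agent → dead chain (kL = 11.0 M⁻¹ min⁻¹)
    2 initiator → spent initiator (k = 9300 M⁻¹ min⁻¹)
    free monomer → uncatalysed product (k = 0.210 min⁻¹)

In zeta, the transfer agent still stands at 99.4% of its charge at 6.00 min. The loss constant's 22.7% meets 24.2% of free monomer in zeta at that time. For delta read at 2.5 min, it gives 53.9% left, and that flask holds 52.0%.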